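**Plan**
1. Cuts: C11=C12 and C11'=C12' (two Wittig reactions on the C10 dialdehyde 2,7-dimethylocta-2,4,6-trienedial), C8–C9 in the ring A half (Sonogashira) and C9'=C10' in the ring B half (Horner–Wadsworth–Emmons). Ring A then loses C8–C10 at C7=C8 (ozonolysis, one-carbon alkynylation), so both rings come from one protected (3S,4S)-3,4-dihydroxy-β-ionone.
2. Ring cut: C1–C6. Each ring is a 2,6,6-trimethylcyclohexene in which the quaternary C1 is bonded to C6 of a tetrasubstituted C5=C6 bond conjugated with C7=C8. That is the pattern left when a tertiary C1 cation is captured by a C5=C6 bond and C6 loses its proton; the trans C3/C4 diol lies outside this event.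
3. Forward: L-tartrate acetonide diester → open-chain C13 trienone with the diol as trans cyclic carbonate → acid ring closure → carbonate exchanged for silyl ethers → ring B C15 salt + C10 dialdehyde → C25 aldehyde; ring A enynyl C15 salt; final Wittig; desilylation.
4. Stereochemistry: C3, C4, C3' and C4' are the two carbinol carbons of L-tartaric acid and are never touched; the S descriptors come only from changed CIP priorities.
5. Double bonds: E from phosphonate and ylide olefinations, from an E enol triflate (9E), and from thermal equilibration of the two Wittig-made bonds.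

Key step: step 9

Remark: positions are given in carotenoid numbering (ring C1–C6, chain from C7; primes for the ring B half; 13–16 serve both halves); TBS = tert-butyl(dimethyl)silyl; it is assumed that minor Z isomers from the olefination steps are removed by chromatography or by the thermal equilibration named in the step.

Step 1
Reactants: 1 dimethyl (4R,5R)-2,2-dimethyl-1,3-dioxolane-4,5-dicarboxylate (dimethyl 2,3-O-isopropylidene-L-tartrate)
Product: 2 methyl (4R,5S)-5-(hydroxymethyl)-2,2-dimethyl-1,3-dioxolane-4-carboxylate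
Conditions: NaBH4 (0.6 equiv), MeOH, 0 °C → rt
Reagents that add atoms: none
Why: Partial hydride reduction of a C2-symmetric diester (statistical desymmetrisation) with a deficit of NaBH4 should stop mainly at the hydroxy ester, which is separated from diol and recovered 1, and no stereocentre is touched.

Step 2
Reactants: 2 methyl (4R,5S)-5-(hydroxymethyl)-2,2-dimethyl-1,3-dioxolane-4-carboxylate
Product: 3 methyl (4R,5S)-2,2-dimethyl-5-({[(trifluoromethyl)sulfonyl]oxy}methyl)-1,3-dioxolane-4-carboxylate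
Conditions: Tf2O, pyridine, CH2Cl2, −20 °C
Reagents that add atoms: trifluoromethanesulfonic anhydride, O=S(=O)(OS(=O)(=O)C(F)(F)F)C(F)(F)F
Why: O-Sulfonylation of the primary alcohol gives the triflate, the leaving group needed for substitution at a carbon deactivated by the β-oxygen of the dioxolane.

Step 3
Reactants: 3 methyl (4R,5S)-2,2-dimethyl-5-({[(trifluoromethyl)sulfonyl]oxy}methyl)-1,3-dioxolane-4-carboxylate; 4 isopropenylmagnesium bromide
Product: 5 methyl (4R,5S)-2,2-dimethyl-5-(2-methylprop-2-en-1-yl)-1,3-dioxolane-4-carboxylate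
Conditions: CuBr·SMe2 (10 mol %), THF, −40 → −20 °C, 4 added slowly
Reagents that add atoms: none
Why: Copper-catalysed cross-coupling of a primary alkyl triflate with an alkenyl Grignard reagent (Kotsuki-type coupling) should displace the triflate at −40 °C much faster than the Grignard reagent adds to the ester, and it builds C1–C2 without touching the stereocentres.

Step 4
Reactants: 5 methyl (4R,5S)-2,2-dimethyl-5-(2-methylprop-2-en-1-yl)-1,3-dioxolane-4-carboxylate
Product: 7 1-[(4R,5S)-2,2-dimethyl-5-(2-methylprop-2-en-1-yl)-1,3-dioxolan-4-yl]ethan-1-one, via Weinreb amide 6 (not isolated)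
Conditions: MeNH(OMe)·HCl, i-PrMgCl, THF, −20 °C; then MeMgBr, 0 °C; aq. NH4Cl
Reagents that add atoms: methylmagnesium bromide, C[Mg]Br; N,O-dimethylhydroxylamine hydrochloride, CNOC.Cl (its atoms stay in 6 only)
Why: Weinreb ketone synthesis in one flask: the magnesium amide turns the ester into the N-methoxy-N-methylamide, whose chelated adduct with MeMgBr stops at the methyl ketone, and the α-carbon sits in the more stable trans-dioxolane so it should not epimerise.

Step 5
Reactants: 7 1-[(4R,5S)-2,2-dimethyl-5-(2-methylprop-2-en-1-yl)-1,3-dioxolan-4-yl]ethan-1-one; 8 triethyl 4-phosphonocrotonate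
Product: 9 ethyl (2E,4E)-5-[(4S,5S)-2,2-dimethyl-5-(2-methylprop-2-en-1-yl)-1,3-dioxolan-4-yl]hexa-2,4-dienoate
Conditions: LiN(SiMe3)2, THF/DMPU, −78 → 0 °C
Reagents that add atoms: none
Why: Vinylogous Horner–Wadsworth–Emmons olefination of the activated α-alkoxy methyl ketone should give the dienoate with E geometry at C7=C8 and mainly E at the new C5=C6 bond, whose geometry is erased again in step 9.

Step 6
Reactants: 9 ethyl (2E,4E)-5-[(4S,5S)-2,2-dimethyl-5-(2-methylprop-2-en-1-yl)-1,3-dioxolan-4-yl]hexa-2,4-dienoate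
Product: 11 (3E,5E)-6-[(4S,5S)-2,2-dimethyl-5-(2-methylprop-2-en-1-yl)-1,3-dioxolan-4-yl]hepta-3,5-dien-2-one, via dienyl Weinreb amide 10 (not isolated)
Conditions: MeNH(OMe)·HCl, i-PrMgCl, THF, −20 °C; then MeMgBr, −20 → 0 °C; aq. NH4Cl
Reagents that add atoms: methylmagnesium bromide, C[Mg]Br; N,O-dimethylhydroxylamine hydrochloride, CNOC.Cl (its atoms stay in 10 only)
Why: The same one-flask Weinreb ketone synthesis converts the dienoate into the methyl dienone, because the chelated adduct of the amide takes up only one methyl group and reacts 1,2.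

Step 7
Reactants: 11 (3E,5E)-6-[(4S,5S)-2,2-dimethyl-5-(2-methylprop-2-en-1-yl)-1,3-dioxolan-4-yl]hepta-3,5-dien-2-one
Product: 12 (3E,5E,7S,8S)-7,8-dihydroxy-6,10-dimethylundeca-3,5,10-trien-2-one
Conditions: AcOH/H2O (4:1), 40 °C
Reagents that add atoms: none
Why: Acid-catalysed acetal hydrolysis frees the diol, and the weak acid should neither protonate the isopropenyl group nor ionise the C4 alcohol next to the electron-poor dienone.

Step 8
Reactants: 12 (3E,5E,7S,8S)-7,8-dihydroxy-6,10-dimethylundeca-3,5,10-trien-2-one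
Product: 13 (4S,5S)-4-(2-methylprop-2-en-1-yl)-5-[(2E,4E)-6-oxohepta-2,4-dien-2-yl]-1,3-dioxolan-2-one
Conditions: 1,1'-carbonyldiimidazole, DMAP (cat.), CH2Cl2, rt
Reagents that add atoms: 1,1'-carbonyldiimidazole, O=C(n1ccnc1)n1ccnc1
Why: Carbonylation of the 1,2-diol by acyl transfer closes the five-membered carbonate with retention at both carbinol carbons, giving the trans-4,5-disubstituted dioxolanone that is stable to strong acid.

Step 9
Reactants: 13 (4S,5S)-4-(2-methylprop-2-en-1-yl)-5-[(2E,4E)-6-oxohepta-2,4-dien-2-yl]-1,3-dioxolan-2-one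
Product: 14 (3aS,7aS)-4,6,6-trimethyl-5-[(1E)-3-oxobut-1-en-1-yl]-3a,6,7,7a-tetrahydro-1,3-benzodioxol-2-one (trans-fused 3,4-carbonate of (3S,4S)-3,4-dihydroxy-β-ionone)
Conditions: conc. H2SO4/AcOH, 0 → 10 °C; then ice-water
Reagents that add atoms: none
Why: Sulfuric acid protonates the 1,1-disubstituted olefin at its CH2 carbon, the tertiary C1 cation is captured by C6 of the C5=C6 bond to form the C1–C6 bond, and the tertiary C5 cation then loses the C6 proton. The closest known reaction is the sulfuric acid cyclisation of pseudoionone to β-ionone (cation–olefin cyclisation of a terpenoid dienone), here applied to a 3,4-dioxygenated substrate for which it has not been demonstrated. The six-membered ring closes in the 6-endo-trig mode with respect to C5=C6 through a chair-like arrangement, and the E/Z geometry of C5=C6 in 13 does not matter because C6 is sp3 in between. No stereocentre is formed: C3 and C4 lie outside the bond reorganisation and are carried over from L-tartrate, held trans by the carbonate. The step needs the double bond to end at C5=C6 and both C–O bonds to survive. The first is secured by conjugation with the C7=C8–C9=O enone under equilibrating acid and by the poor hyperconjugative donor ability of the C4–H bond on the carbonate-bearing carbon; the second by an isopropenyl initiator that leaves C3–O homoallylic and not allylic, by the electron-poor dienone next to C4–O, and by a cyclic carbonate whose carbonyl oxygen cannot reach either cation.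

Step 10
Reactants: 14 (3aS,7aS)-4,6,6-trimethyl-5-[(1E)-3-oxobut-1-en-1-yl]-3a,6,7,7a-tetrahydro-1,3-benzodioxol-2-one
Product: 15 (3E)-4-[(3S,4S)-3,4-dihydroxy-2,6,6-trimethylcyclohex-1-en-1-yl]but-3-en-2-one
Conditions: K2CO3 (0.2 equiv), MeOH, 0 °C → rt
Reagents that add atoms: none
Why: Base-catalysed transesterification (methanolysis) of the strained trans-fused carbonate releases the diol as dimethyl carbonate, and the hindered dienone should not add methoxide.

Step 11
Reactants: 15 (3E)-4-[(3S,4S)-3,4-dihydroxy-2,6,6-trimethylcyclohex-1-en-1-yl]but-3-en-2-one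
Product: 16 (3E)-4-[(3S,4S)-3,4-bis(TBSO)-2,6,6-trimethylcyclohex-1-en-1-yl]but-3-en-2-one
Conditions: TBSOTf, 2,6-lutidine, CH2Cl2, −40 → 0 °C
Reagents that add atoms: tert-butyldimethylsilyl trifluoromethanesulfonate, CC(C)(C)[Si](C)(C)OS(=O)(=O)C(F)(F)F
Why: Silylation with the silyl triflate reaches the hindered allylic C4 hydroxyl as well, and the two silyl ethers withstand the carbanion, hydride, ozone and organolithium steps ahead and leave with fluoride at the end.

Step 12
Reactants: 16 (3E)-4-[(3S,4S)-3,4-bis(TBSO)-2,6,6-trimethylcyclohex-1-en-1-yl]but-3-en-2-one; 17 triethyl phosphonoacetate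
Product: 18 ethyl (2E,4E)-5-[(3S,4S)-3,4-bis(TBSO)-2,6,6-trimethylcyclohex-1-en-1-yl]-3-methylpenta-2,4-dienoate
Conditions: NaH, THF, 0 °C → reflux
Reagents that add atoms: none
Why: Horner–Wadsworth–Emmons olefination of the methyl ketone, as practised on β-ionone, should set the trisubstituted C9'=C10' bond mainly E, and the minor 9'Z ester is removed by chromatography.

Step 13
Reactants: 18 ethyl (2E,4E)-5-[(3S,4S)-3,4-bis(TBSO)-2,6,6-trimethylcyclohex-1-en-1-yl]-3-methylpenta-2,4-dienoate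
Product: 19 (2E,4E)-5-[(3S,4S)-3,4-bis(TBSO)-2,6,6-trimethylcyclohex-1-en-1-yl]-3-methylpenta-2,4-dien-1-ol
Conditions: i-Bu2AlH, CH2Cl2, −78 °C; aq. potassium sodium tartrate
Reagents that add atoms: none
Why: 1,2-Reduction of the conjugated ester by the aluminium hydride gives the allylic alcohol and leaves the silyl ethers and the diene untouched.

Step 14
Reactants: 19 (2E,4E)-5-[(3S,4S)-3,4-bis(TBSO)-2,6,6-trimethylcyclohex-1-en-1-yl]-3-methylpenta-2,4-dien-1-ol
Product: 21 {(2E,4E)-5-[(3S,4S)-3,4-bis(TBSO)-2,6,6-trimethylcyclohex-1-en-1-yl]-3-methylpenta-2,4-dien-1-yl}(triphenyl)phosphonium bromide, via allylic bromide 20 (not isolated)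
Conditions: CBr4, PPh3, CH2Cl2, −20 → 0 °C; then PPh3, rt
Reagents that add atoms: carbon tetrabromide, BrC(Br)(Br)Br; triphenylphosphine, c1ccc(cc1)P(c1ccccc1)c1ccccc1
Why: Appel bromination of the primary allylic alcohol followed by SN2 quaternisation of PPh3 works under neutral conditions, which avoids an allyl cation and so keeps the 9'E geometry and the acid-labile allylic C4' ether.

Step 15
Reactants: 21 {(2E,4E)-5-[(3S,4S)-3,4-bis(TBSO)-2,6,6-trimethylcyclohex-1-en-1-yl]-3-methylpenta-2,4-dien-1-yl}(triphenyl)phosphonium bromide; 22 (2E,4E,6E)-2,7-dimethylocta-2,4,6-trienedial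
Product: 23 (2E,4E,6E,8E,10E,12E)-13-[(3S,4S)-3,4-bis(TBSO)-2,6,6-trimethylcyclohex-1-en-1-yl]-2,7,11-trimethyltrideca-2,4,6,8,10,12-hexaenal
Conditions: NaOMe added slowly to 21 and 22 (3 equiv), MeOH/CH2Cl2, 0 °C; then heptane, 80 °C
Reagents that add atoms: none
Why: Wittig olefination of one aldehyde group of the symmetrical dialdehyde by the semi-stabilised allylic ylide forms C11'=C12' (excess dialdehyde suppresses double condensation), and heating converts the hindered 11'Z isomer into the all-E aldehyde.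

Step 16
Reactants: 16 (3E)-4-[(3S,4S)-3,4-bis(TBSO)-2,6,6-trimethylcyclohex-1-en-1-yl]but-3-en-2-one
Product: 24 (3S,4S)-3,4-bis(TBSO)-2,6,6-trimethylcyclohex-1-ene-1-carbaldehyde
Conditions: O3 (1 equiv), CH2Cl2/MeOH, −78 °C; then Me2S
Reagents that add atoms: ozone, [O-][O+]=O
Why: Ozonolysis with reductive work-up should cleave the disubstituted C7=C8 bond in preference to the tetrasubstituted C5=C6 bond, which is shielded by the gem-dimethyl group, the C5 methyl group and the C4 silyl ether, as in the ozonolysis of β-ionone to β-cyclocitral.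

Step 17
Reactants: 24 (3S,4S)-3,4-bis(TBSO)-2,6,6-trimethylcyclohex-1-ene-1-carbaldehyde
Product: 25 (3S,4S)-1-(2,2-dibromoethenyl)-3,4-bis(TBSO)-2,6,6-trimethylcyclohex-1-ene
Conditions: CBr4, PPh3, CH2Cl2, 0 °C
Reagents that add atoms: carbon tetrabromide, BrC(Br)(Br)Br
Why: First stage of the Corey–Fuchs alkyne synthesis (Ramirez dibromo-olefination): the ylide Ph3P=CBr2 formed from CBr4 and PPh3 converts the aldehyde into the 1,1-dibromoalkene and brings in C8.

Step 18
Reactants: 25 (3S,4S)-1-(2,2-dibromoethenyl)-3,4-bis(TBSO)-2,6,6-trimethylcyclohex-1-ene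
Product: 27 (3S,4S)-3,4-bis(TBSO)-1-ethynyl-2,6,6-trimethylcyclohex-1-ene, via lithium acetylide 26 (not isolated)
Conditions: n-BuLi (2.2 equiv), THF, −78 °C; then H2O
Reagents that add atoms: none
Why: Second stage of the Corey–Fuchs synthesis: bromine–lithium exchange, α-elimination with 1,2-shift (Fritsch–Buttenberg–Wiechell rearrangement) and deprotonation give the lithium acetylide, which is protonated on quenching.

Step 19
Reactants: 28 ethyl acetoacetate
Product: 29 ethyl (2E)-3-{[(trifluoromethyl)sulfonyl]oxy}but-2-enoate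
Conditions: Tf2O, aq. Me4NOH, hexane, 5 °C → rt
Reagents that add atoms: trifluoromethanesulfonic anhydride, O=S(=O)(OS(=O)(=O)C(F)(F)F)C(F)(F)F
Why: O-Sulfonylation of the β-keto ester enolate with a non-chelating tetramethylammonium counter-ion should proceed through the extended enolate and give the E enol triflate, whereas a chelated lithium enolate would give Z.

Step 20
Reactants: 27 (3S,4S)-3,4-bis(TBSO)-1-ethynyl-2,6,6-trimethylcyclohex-1-ene; 29 ethyl (2E)-3-{[(trifluoromethyl)sulfonyl]oxy}but-2-enoate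
Product: 30 ethyl (2E)-5-[(3S,4S)-3,4-bis(TBSO)-2,6,6-trimethylcyclohex-1-en-1-yl]-3-methylpent-2-en-4-ynoate
Conditions: Pd(PPh3)4 (5 mol %), CuI (10 mol %), Et3N, THF, rt
Reagents that add atoms: none
Why: Sonogashira coupling of the terminal alkyne with the electron-poor alkenyl triflate forms the C8–C9 bond with retention of the triflate geometry, which fixes 9E.

Step 21
Reactants: 30 ethyl (2E)-5-[(3S,4S)-3,4-bis(TBSO)-2,6,6-trimethylcyclohex-1-en-1-yl]-3-methylpent-2-en-4-ynoate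
Product: 31 (2E)-5-[(3S,4S)-3,4-bis(TBSO)-2,6,6-trimethylcyclohex-1-en-1-yl]-3-methylpent-2-en-4-yn-1-ol
Conditions: i-Bu2AlH, CH2Cl2, −78 °C; aq. potassium sodium tartrate
Reagents that add atoms: none
Why: 1,2-Reduction of the conjugated ester by the aluminium hydride gives the allylic alcohol without touching the enyne or the silyl ethers.

Step 22
Reactants: 31 (2E)-5-[(3S,4S)-3,4-bis(TBSO)-2,6,6-trimethylcyclohex-1-en-1-yl]-3-methylpent-2-en-4-yn-1-ol
Product: 33 {(2E)-5-[(3S,4S)-3,4-bis(TBSO)-2,6,6-trimethylcyclohex-1-en-1-yl]-3-methylpent-2-en-4-yn-1-yl}(triphenyl)phosphonium bromide, via enynyl bromide 32 (not isolated)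
Conditions: CBr4, PPh3, CH2Cl2, −20 °C; then PPh3, rt
Reagents that add atoms: carbon tetrabromide, BrC(Br)(Br)Br; triphenylphosphine, c1ccc(cc1)P(c1ccccc1)c1ccccc1
Why: Appel bromination and SN2 quaternisation under neutral conditions give the enynyl Wittig salt without passing through an allyl cation, so the 9E geometry set in step 20 is kept.

Step 23
Reactants: 23 (2E,4E,6E,8E,10E,12E)-13-[(3S,4S)-3,4-bis(TBSO)-2,6,6-trimethylcyclohex-1-en-1-yl]-2,7,11-trimethyltrideca-2,4,6,8,10,12-hexaenal; 33 {(2E)-5-[(3S,4S)-3,4-bis(TBSO)-2,6,6-trimethylcyclohex-1-en-1-yl]-3-methylpent-2-en-4-yn-1-yl}(triphenyl)phosphonium bromide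
Product: 34 (3S,4S,3'S,4'S)-3,4,3',4'-tetrakis(TBSO)-7,8-didehydro-β,β-carotene (all-E)
Conditions: NaOMe, MeOH/CH2Cl2, 0 °C → rt; then heptane, 80 °C, dark, Ar
Reagents that add atoms: none
Why: Wittig olefination of the polyenal by the semi-stabilised enynyl ylide forms C11=C12 with the ylide's 9E geometry retained, and gentle heating should convert the hindered 11Z isomer to the all-E chain without iodine, which would equilibrate the 9E enyne.

Step 24
Reactants: 34 (3S,4S,3'S,4'S)-3,4,3',4'-tetrakis(TBSO)-7,8-didehydro-β,β-carotene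
Product: 35 (3S,4S,3'S,4'S)-7,8-didehydro-β,β-carotene-3,4,3',4'-tetrol (all-E)
Conditions: Bu4NF, THF, rt, dark, Ar
Reagents that add atoms: none
Why: Fluoride-mediated cleavage of the four silyl ethers under non-acidic conditions spares the acid-labile allylic C4 and C4' alcohols and the polyene, and no stereocentre is touched.

**Compound list**
1 | dimethyl (4R,5R)-2,2-dimethyl-1,3-dioxolane-4,5-dicarboxylate | COC(=O)[C@@H]1OC(C)(C)O[C@H]1C(=O)OC | starting material
2 | methyl (4R,5S)-5-(hydroxymethyl)-2,2-dimethyl-1,3-dioxolane-4-carboxylate | COC(=O)[C@@H]1OC(C)(C)O[C@H]1CO | intermediate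
3 | methyl (4R,5S)-2,2-dimethyl-5-({[(trifluoromethyl)sulfonyl]oxy}methyl)-1,3-dioxolane-4-carboxylate | COC(=O)[C@@H]1OC(C)(C)O[C@H]1COS(=O)(=O)C(F)(F)F | intermediate
4 | isopropenylmagnesium bromide | C=C(C)[Mg]Br | starting material
5 | methyl (4R,5S)-2,2-dimethyl-5-(2-methylprop-2-en-1-yl)-1,3-dioxolane-4-carboxylate | COC(=O)[C@@H]1OC(C)(C)O[C@H]1CC(C)=C | intermediate
6 | (4R,5S)-N-methoxy-N,2,2-trimethyl-5-(2-methylprop-2-en-1-yl)-1,3-dioxolane-4-carboxamide | CON(C)C(=O)[C@@H]1OC(C)(C)O[C@H]1CC(C)=C | intermediate (not isolated)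
7 | 1-[(4R,5S)-2,2-dimethyl-5-(2-methylprop-2-en-1-yl)-1,3-dioxolan-4-yl]ethan-1-one | CC(=O)[C@@H]1OC(C)(C)O[C@H]1CC(C)=C | intermediate
8 | triethyl 4-phosphonocrotonate | CCOC(=O)/C=C/CP(=O)(OCC)OCC | starting material
9 | ethyl (2E,4E)-5-[(4S,5S)-2,2-dimethyl-5-(2-methylprop-2-en-1-yl)-1,3-dioxolan-4-yl]hexa-2,4-dienoate | CCOC(=O)/C=C/C=C(\C)[C@@H]1OC(C)(C)O[C@H]1CC(C)=C | intermediate
10 | (2E,4E)-N-methoxy-N-methyl-5-[(4S,5S)-2,2-dimethyl-5-(2-methylprop-2-en-1-yl)-1,3-dioxolan-4-yl]hexa-2,4-dienamide | CON(C)C(=O)/C=C/C=C(\C)[C@@H]1OC(C)(C)O[C@H]1CC(C)=C | intermediate (not isolated)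
11 | (3E,5E)-6-[(4S,5S)-2,2-dimethyl-5-(2-methylprop-2-en-1-yl)-1,3-dioxolan-4-yl]hepta-3,5-dien-2-one | CC(=O)/C=C/C=C(\C)[C@@H]1OC(C)(C)O[C@H]1CC(C)=C | intermediate
12 | (3E,5E,7S,8S)-7,8-dihydroxy-6,10-dimethylundeca-3,5,10-trien-2-one | CC(=O)/C=C/C=C(\C)[C@H](O)[C@@H](O)CC(C)=C | intermediate
13 | (4S,5S)-4-(2-methylprop-2-en-1-yl)-5-[(2E,4E)-6-oxohepta-2,4-dien-2-yl]-1,3-dioxolan-2-one | CC(=O)/C=C/C=C(\C)[C@@H]1OC(=O)O[C@H]1CC(C)=C | intermediate
14 | (3aS,7aS)-4,6,6-trimethyl-5-[(1E)-3-oxobut-1-en-1-yl]-3a,6,7,7a-tetrahydro-1,3-benzodioxol-2-one | CC(=O)/C=C/C1=C(C)[C@@H]2OC(=O)O[C@H]2CC1(C)C | intermediate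
15 | (3E)-4-[(3S,4S)-3,4-dihydroxy-2,6,6-trimethylcyclohex-1-en-1-yl]but-3-en-2-one | CC(=O)/C=C/C1=C(C)[C@H](O)[C@@H](O)CC1(C)C | intermediate
16 | (3E)-4-[(3S,4S)-3,4-bis(TBSO)-2,6,6-trimethylcyclohex-1-en-1-yl]but-3-en-2-one | CC(=O)/C=C/C1=C(C)[C@H](O[Si](C)(C)C(C)(C)C)[C@@H](O[Si](C)(C)C(C)(C)C)CC1(C)C | intermediate
17 | triethyl phosphonoacetate | CCOC(=O)CP(=O)(OCC)OCC | starting material
18 | ethyl (2E,4E)-5-[(3S,4S)-3,4-bis(TBSO)-2,6,6-trimethylcyclohex-1-en-1-yl]-3-methylpenta-2,4-dienoate | CCOC(=O)/C=C(C)/C=C/C1=C(C)[C@H](O[Si](C)(C)C(C)(C)C)[C@@H](O[Si](C)(C)C(C)(C)C)CC1(C)C | intermediate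
19 | (2E,4E)-5-[(3S,4S)-3,4-bis(TBSO)-2,6,6-trimethylcyclohex-1-en-1-yl]-3-methylpenta-2,4-dien-1-ol | OC/C=C(C)/C=C/C1=C(C)[C@H](O[Si](C)(C)C(C)(C)C)[C@@H](O[Si](C)(C)C(C)(C)C)CC1(C)C | intermediate
20 | (3S,4S)-1-[(1E,3E)-5-bromo-3-methylpenta-1,3-dien-1-yl]-3,4-bis(TBSO)-2,6,6-trimethylcyclohex-1-ene | BrC/C=C(C)/C=C/C1=C(C)[C@H](O[Si](C)(C)C(C)(C)C)[C@@H](O[Si](C)(C)C(C)(C)C)CC1(C)C | intermediate (not isolated)
21 | {(2E,4E)-5-[(3S,4S)-3,4-bis(TBSO)-2,6,6-trimethylcyclohex-1-en-1-yl]-3-methylpenta-2,4-dien-1-yl}(triphenyl)phosphonium bromide | [Br-].c1ccccc1[P+](c1ccccc1)(c1ccccc1)C/C=C(C)/C=C/C1=C(C)[C@H](O[Si](C)(C)C(C)(C)C)[C@@H](O[Si](C)(C)C(C)(C)C)CC1(C)C | intermediate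
22 | (2E,4E,6E)-2,7-dimethylocta-2,4,6-trienedial | O=C/C(C)=C/C=C/C=C(\C)C=O | starting material
23 | (2E,4E,6E,8E,10E,12E)-13-[(3S,4S)-3,4-bis(TBSO)-2,6,6-trimethylcyclohex-1-en-1-yl]-2,7,11-trimethyltrideca-2,4,6,8,10,12-hexaenal | O=C/C(C)=C/C=C/C=C(C)/C=C/C=C(C)/C=C/C1=C(C)[C@H](O[Si](C)(C)C(C)(C)C)[C@@H](O[Si](C)(C)C(C)(C)C)CC1(C)C | intermediate
24 | (3S,4S)-3,4-bis(TBSO)-2,6,6-trimethylcyclohex-1-ene-1-carbaldehyde | O=CC1=C(C)[C@H](O[Si](C)(C)C(C)(C)C)[C@@H](O[Si](C)(C)C(C)(C)C)CC1(C)C | intermediate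
25 | (3S,4S)-1-(2,2-dibromoethenyl)-3,4-bis(TBSO)-2,6,6-trimethylcyclohex-1-ene | BrC(Br)=CC1=C(C)[C@H](O[Si](C)(C)C(C)(C)C)[C@@H](O[Si](C)(C)C(C)(C)C)CC1(C)C | intermediate
26 | lithium {[(3S,4S)-3,4-bis(TBSO)-2,6,6-trimethylcyclohex-1-en-1-yl]ethynide} | [Li]C#CC1=C(C)[C@H](O[Si](C)(C)C(C)(C)C)[C@@H](O[Si](C)(C)C(C)(C)C)CC1(C)C | intermediate (not isolated)
27 | (3S,4S)-3,4-bis(TBSO)-1-ethynyl-2,6,6-trimethylcyclohex-1-ene | C#CC1=C(C)[C@H](O[Si](C)(C)C(C)(C)C)[C@@H](O[Si](C)(C)C(C)(C)C)CC1(C)C | intermediate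
28 | ethyl acetoacetate | CCOC(=O)CC(C)=O | starting material
29 | ethyl (2E)-3-{[(trifluoromethyl)sulfonyl]oxy}but-2-enoate | CCOC(=O)/C=C(\C)OS(=O)(=O)C(F)(F)F | intermediate
30 | ethyl (2E)-5-[(3S,4S)-3,4-bis(TBSO)-2,6,6-trimethylcyclohex-1-en-1-yl]-3-methylpent-2-en-4-ynoate | CCOC(=O)/C=C(\C)C#CC1=C(C)[C@H](O[Si](C)(C)C(C)(C)C)[C@@H](O[Si](C)(C)C(C)(C)C)CC1(C)C | intermediate
31 | (2E)-5-[(3S,4S)-3,4-bis(TBSO)-2,6,6-trimethylcyclohex-1-en-1-yl]-3-methylpent-2-en-4-yn-1-ol | OC/C=C(\C)C#CC1=C(C)[C@H](O[Si](C)(C)C(C)(C)C)[C@@H](O[Si](C)(C)C(C)(C)C)CC1(C)C | intermediate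
32 | (3S,4S)-1-[(3E)-5-bromo-3-methylpent-3-en-1-yn-1-yl]-3,4-bis(TBSO)-2,6,6-trimethylcyclohex-1-ene | BrC/C=C(\C)C#CC1=C(C)[C@H](O[Si](C)(C)C(C)(C)C)[C@@H](O[Si](C)(C)C(C)(C)C)CC1(C)C | intermediate (not isolated)
33 | {(2E)-5-[(3S,4S)-3,4-bis(TBSO)-2,6,6-trimethylcyclohex-1-en-1-yl]-3-methylpent-2-en-4-yn-1-yl}(triphenyl)phosphonium bromide | [Br-].c1ccccc1[P+](c1ccccc1)(c1ccccc1)C/C=C(\C)C#CC1=C(C)[C@H](O[Si](C)(C)C(C)(C)C)[C@@H](O[Si](C)(C)C(C)(C)C)CC1(C)C | intermediate
34 | (3S,4S,3'S,4'S)-3,4,3',4'-tetrakis(TBSO)-7,8-didehydro-β,β-carotene (all-E) | CC1=C(C#C/C(C)=C/C=C/C(C)=C/C=C/C=C(C)/C=C/C=C(C)/C=C/C2=C(C)[C@H](O[Si](C)(C)C(C)(C)C)[C@@H](O[Si](C)(C)C(C)(C)C)CC2(C)C)C(C)(C)C[C@H](O[Si](C)(C)C(C)(C)C)[C@H]1O[Si](C)(C)C(C)(C)C | intermediate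
35 | (3S,4S,3'S,4'S)-7,8-didehydro-β,β-carotene-3,4,3',4'-tetrol (all-E) | CC1=C(C#C/C(C)=C/C=C/C(C)=C/C=C/C=C(C)/C=C/C=C(C)/C=C/C2=C(C)[C@H](O)[C@@H](O)CC2(C)C)C(C)(C)C[C@H](O)[C@H]1O | target

**Step count**
Total: 24 steps. Longest linear sequence: 19 steps (steps 1–11, 16–18, 20–24).

**Steps most likely to fail**

Step 9. Ring closure may be outrun by proton loss from the C1 cation toward C2, which gives the 2-methylprop-1-enyl isomer whose allylic C3–O bond then ionises in strong acid. The cation may also simply be hydrated, or the C5 cation may shed the C4 proton and destroy that stereocentre. The fallback sets out from 13 and comes back at 14, closing the same C1–C6 bond with a metal electrophile instead of a proton. Hg(OTf)2·PhNMe2 in MeCN at −20 °C adds divalent mercury to the CH2 end of the isopropenyl group under buffered conditions in which the dienone is not O-protonated and no strong acid is present. C6 captures the C1 cation, and brine work-up gives the organomercury chloride (3aS,7aS)-6-[(chloromercurio)methyl]-4,6-dimethyl-5-[(1E)-3-oxobut-1-en-1-yl]-3a,6,7,7a-tetrahydro-1,3-benzodioxol-2-one F1 as a mixture of C6 epimers. Radical hydrodemercuration with Bu3SnH and AIBN in toluene turns CH2HgCl into the second C1 methyl group and gives 14.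

Step 5. The delocalised phosphonate anion may enolise the α-alkoxy ketone instead of adding to it, returning ketone or causing β-elimination of the C3 oxygen, and addition to a ketone is slow. The fallback sets out from 7 and comes back at 11, building the dienone the way pseudoionone is made from citral. Horner–Wadsworth–Emmons reaction of 7 with the more reactive triethyl phosphonoacetate 17 (NaH, THF) gives ethyl (2E)-3-[(4S,5S)-2,2-dimethyl-5-(2-methylprop-2-en-1-yl)-1,3-dioxolan-4-yl]but-2-enoate F2. Reduction with i-Bu2AlH gives (2E)-3-[(4S,5S)-2,2-dimethyl-5-(2-methylprop-2-en-1-yl)-1,3-dioxolan-4-yl]but-2-en-1-ol F3, and MnO2 oxidation gives (2E)-3-[(4S,5S)-2,2-dimethyl-5-(2-methylprop-2-en-1-yl)-1,3-dioxolan-4-yl]but-2-enal F4. Aldol condensation with acetone (aq. NaOH, acetone, rt) then gives 11 directly, so that 9 and 10 are bypassed.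

Step 16. Ozone may also attack the ring C5=C6 bond, giving over-oxidation and poor site selectivity. The fallback sets out from 16 and comes back at 24, using the electrophilicity of the enone instead of the nucleophilicity of an olefin. Nucleophilic epoxidation (H2O2, NaOH, MeOH, 0 °C) touches only the enone C7=C8 bond and gives the trans epoxy ketone 1-{3-[(3S,4S)-3,4-bis(TBSO)-2,6,6-trimethylcyclohex-1-en-1-yl]oxiran-2-yl}ethan-1-one F5. Periodic acid (H5IO6, THF/H2O, 0 °C) cleaves the epoxide between C7 and C8 to give 24.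

**Further compounds**
F1 | step 9 | (3aS,7aS)-6-[(chloromercurio)methyl]-4,6-dimethyl-5-[(1E)-3-oxobut-1-en-1-yl]-3a,6,7,7a-tetrahydro-1,3-benzodioxol-2-one (C6 epimers) | CC(=O)/C=C/C1=C(C)[C@@H]2OC(=O)O[C@H]2CC1(C)C[Hg]Cl
F2 | step 5 | ethyl (2E)-3-[(4S,5S)-2,2-dimethyl-5-(2-methylprop-2-en-1-yl)-1,3-dioxolan-4-yl]but-2-enoate | CCOC(=O)/C=C(\C)[C@@H]1OC(C)(C)O[C@H]1CC(C)=C
F3 | step 5 | (2E)-3-[(4S,5S)-2,2-dimethyl-5-(2-methylprop-2-en-1-yl)-1,3-dioxolan-4-yl]but-2-en-1-ol | OC/C=C(\C)[C@@H]1OC(C)(C)O[C@H]1CC(C)=C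
F4 | step 5 | (2E)-3-[(4S,5S)-2,2-dimethyl-5-(2-methylprop-2-en-1-yl)-1,3-dioxolan-4-yl]but-2-enal | O=C/C=C(\C)[C@@H]1OC(C)(C)O[C@H]1CC(C)=C
F5 | step 16 | 1-{3-[(3S,4S)-3,4-bis(TBSO)-2,6,6-trimethylcyclohex-1-en-1-yl]oxiran-2-yl}ethan-1-one (trans epoxide, two diastereomers) | CC(=O)C1OC1C1=C(C)[C@H](O[Si](C)(C)C(C)(C)C)[C@@H](O[Si](C)(C)C(C)(C)C)CC1(C)C
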